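Ring A is cut across C8–C8a and C6–C7 into a four-carbon cyclobutenone (C4a, C5, C6, C8a) and a two-carbon siloxyalkyne (C7, C8), each partner carrying its prenyl group on the carbon destined to lie between two oxygens. One thermal Danheiser benzannulation then closes ring A as a pentasubstituted phenol and delivers O1, O5 and O7 as free hydroxyl, methyl ether and silyl ether. The step exploits the alternating O–C(prenyl)–O–C(prenyl)–O array running from C5 to C8a of ring A. Its precursors are 3-methoxy-2-prenylcyclobutenone and a prenylated triisopropylsiloxyalkyne; ring C follows by directed lithiation, chalcone formation and Algar–Flynn–Oyamada oxidation.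

Key step: step 5

Remark: O5 is carried as a methyl ether so that it can be removed last by chelation-controlled MgI2 demethylation, which tolerates prenyl groups; intermediates 14, 25 and 26 are racemic and their stereocentres vanish before the achiral target.

Step 1
Reactants: 1 chloroacetaldehyde dimethyl acetal; 2 prenyl bromide
Product: 4 1-methoxy-5-methylhex-4-en-1-yne, via lithium methoxyacetylide 3 (not isolated)
Conditions: LiNEt2 (3.0 equiv, from n-BuLi and Et2NH), THF, 0 °C; then 2, DMPU, −78 °C → rt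
Reagents that add atoms: none
Why: Double elimination and deprotonation of the chloroacetal by exactly three equivalents of amide base gives the alkoxyacetylide, whose SN2 alkylation at the primary carbon of the allylic bromide is standard ynol ether chemistry, and the absence of excess base should prevent isomerisation of the skipped enyne.

Step 2
Reactants: 4 1-methoxy-5-methylhex-4-en-1-yne; 5 trichloroacetyl chloride
Product: 7 4,4-dichloro-3-methoxy-2-(3-methylbut-2-en-1-yl)cyclobut-2-en-1-one, via dichloroketene 6 (not isolated)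
Conditions: Zn–Cu couple, Et2O/DME, 0 °C → rt (5 added slowly)
Reagents that add atoms: none
Why: Ketene–alkyne [2+2] cycloaddition in which the nucleophilic β-carbon of the ynol ether bonds to the ketene carbonyl carbon, so the CCl2 carbon ends next to the methoxy-bearing carbon, while the unactivated prenyl alkene is far less reactive and DME sequesters ZnCl2.

Step 3
Reactants: 7 4,4-dichloro-3-methoxy-2-(3-methylbut-2-en-1-yl)cyclobut-2-en-1-one
Product: 8 3-methoxy-2-(3-methylbut-2-en-1-yl)cyclobut-2-en-1-one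
Conditions: Zn dust, AcOH, TMEDA, EtOH, 0 °C → rt
Reagents that add atoms: none
Why: Buffered zinc reduction of an α,α-dichloroketone (reductive dechlorination through zinc enolates) should remove both chlorines without touching the vinylogous ester or the isolated alkene.

Step 4
Reactants: 9 methyl 4-methylpent-3-enoate
Product: 12 triisopropyl[(5-methylhex-4-en-1-yn-1-yl)oxy]silane, via dibromo enolate 10 (not isolated), via lithium ynolate 11 (not isolated)
Conditions: CH2Br2, lithium 2,2,6,6-tetramethylpiperidide (2.1 equiv, from n-BuLi and the amine), THF, −78 °C; then 9; n-BuLi, −78 → 0 °C; i-Pr3SiCl, −78 °C → rt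
Reagents that add atoms: dibromomethane BrCBr; triisopropylsilyl chloride CC(C)[Si](Cl)(C(C)C)C(C)C
Why: Kowalski ester homologation, in which LiCHBr2 adds to the ester, the derived dibromo enolate undergoes bromine–lithium exchange and a carbenoid 1,2-shift to the ynolate, and the bulky silyl chloride captures the ynolate on oxygen; the low temperature and the weakly basic carbenoid should limit α-deprotonation.

Step 5
Reactants: 8 3-methoxy-2-(3-methylbut-2-en-1-yl)cyclobut-2-en-1-one; 12 triisopropyl[(5-methylhex-4-en-1-yn-1-yl)oxy]silane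
Product: 17 5-methoxy-2,4-bis(3-methylbut-2-en-1-yl)-3-[(triisopropylsilyl)oxy]phenol, via vinylketene 13 (not isolated), via cyclobutenone adduct 14 (not isolated), via dienylketene 15 (not isolated), via cyclohexadienone 16 (not isolated)
Conditions: PhMe (0.5 M), 12 (1.2 equiv), 80 °C then 110 °C, sealed tube
Reagents that add atoms: none
Why: Heating should open 8 by four-electron electrocyclic cleavage of its C1–C4 bond to vinylketene 13, which the electron-rich alkyne 12 captures in a ketene–alkyne [2+2] across the ketene C=C to give 14. Adduct 14 opens again (four-electron cleavage of its C1–C4 bond) to dienylketene 15, whose thermal disrotatory six-electron electrocyclisation joins the ketene carbon to the CH2 terminus (C8a–C4a) and closes ring A as dienone 16, which tautomerises to phenol 17; the net new skeletal bonds are C8–C8a and C6–C7. This is the Danheiser benzannulation of a cyclobutenone with a siloxyalkyne, a known route to resorcinol monosilyl ethers, applied here to a 3-alkoxycyclobutenone. No stereocentre survives, since the quaternary carbon of racemic 14 becomes aromatic C6. The step needs the regiochemistry of the [2+2], and the polarisation of the ynol ether secures it: its nucleophilic prenyl-bearing carbon bonds to the electrophilic ketene carbonyl carbon, so O1–H, O7–Si and O5–Me emerge differentiated with prenyl groups at C8 and C6. Chemoselectivity over the two trisubstituted alkenes should follow from the much higher ketenophilicity of the siloxyalkyne, and the slight excess of 12 limits acylation of the product phenol by 13.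

Step 6
Reactants: 17 5-methoxy-2,4-bis(3-methylbut-2-en-1-yl)-3-[(triisopropylsilyl)oxy]phenol
Product: 18 triisopropyl[3-methoxy-5-(methoxymethoxy)-2,6-bis(3-methylbut-2-en-1-yl)phenoxy]silane
Conditions: NaH, MOMCl, THF, 0 °C → rt
Reagents that add atoms: chloromethyl methyl ether COCCl
Why: Williamson-type O-alkylation of the sodium phenoxide gives an acetal ether that is inert to n-BuLi and serves as directing group in the metalation that follows.

Step 7
Reactants: 19 4-(prop-2-en-1-yloxy)benzaldehyde; 20 diethyl {2-[methoxy(methyl)amino]-2-oxoethyl}phosphonate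
Product: 21 (2E)-N-methoxy-N-methyl-3-[4-(prop-2-en-1-yloxy)phenyl]prop-2-enamide
Conditions: NaH, THF, 0 °C → rt
Reagents that add atoms: none
Why: Horner–Wadsworth–Emmons olefination of an aromatic aldehyde with a stabilised amide phosphonate is reliably E-selective.

Step 8
Reactants: 18 triisopropyl[3-methoxy-5-(methoxymethoxy)-2,6-bis(3-methylbut-2-en-1-yl)phenoxy]silane; 21 (2E)-N-methoxy-N-methyl-3-[4-(prop-2-en-1-yloxy)phenyl]prop-2-enamide
Product: 23 (2E)-1-{6-methoxy-2-(methoxymethoxy)-3,5-bis(3-methylbut-2-en-1-yl)-4-[(triisopropylsilyl)oxy]phenyl}-3-[4-(prop-2-en-1-yloxy)phenyl]prop-2-en-1-one, via aryllithium 22 (not isolated)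
Conditions: n-BuLi, THF, 0 °C, 1 h; then 21, −78 → 0 °C
Reagents that add atoms: none
Why: Directed ortho-metalation at the only ring C–H, which is flanked by the OMOM and OMe groups, followed by acyl substitution on the Weinreb amide, whose chelated tetrahedral intermediate prevents over-addition and favours 1,2-attack, should give the chalcone directly.

Step 9
Reactants: 23 (2E)-1-{6-methoxy-2-(methoxymethoxy)-3,5-bis(3-methylbut-2-en-1-yl)-4-[(triisopropylsilyl)oxy]phenyl}-3-[4-(prop-2-en-1-yloxy)phenyl]prop-2-en-1-one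
Product: 24 (2E)-1-{2-hydroxy-6-methoxy-3,5-bis(3-methylbut-2-en-1-yl)-4-[(triisopropylsilyl)oxy]phenyl}-3-[4-(prop-2-en-1-yloxy)phenyl]prop-2-en-1-one
Conditions: HCl (aq., 2 M), MeOH/THF, rt
Reagents that add atoms: none
Why: Acid-catalysed acetal methanolysis of the only acetal present, which sits ortho to the ketone and cleaves under conditions mild enough to keep the aryl silyl and allyl ethers and the prenyl groups, as is usual for prenylated chalcones.

Step 10
Reactants: 24 (2E)-1-{2-hydroxy-6-methoxy-3,5-bis(3-methylbut-2-en-1-yl)-4-[(triisopropylsilyl)oxy]phenyl}-3-[4-(prop-2-en-1-yloxy)phenyl]prop-2-en-1-one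
Product: 27 3-hydroxy-5-methoxy-6,8-bis(3-methylbut-2-en-1-yl)-2-[4-(prop-2-en-1-yloxy)phenyl]-7-[(triisopropylsilyl)oxy]-4H-chromen-4-one, via chalcone epoxide 25 (not isolated), via dihydroflavonol 26 (not isolated)
Conditions: 30% H2O2, aq. NaOH, MeOH/THF, 0 °C → rt
Reagents that add atoms: hydrogen peroxide OO
Why: Algar–Flynn–Oyamada oxidation, in which hydroperoxide epoxidises the enone, the phenoxide opens the epoxide 6-endo at the benzylic carbon (favoured by the 4-alkoxyphenyl group) to the trans-dihydroflavonol, and in situ dehydrogenation removes both transient stereocentres; nucleophilic peroxide leaves the prenyl and allyl alkenes alone and the di-ortho-substituted aryl silyl ether is shielded from hydroxide at 0 °C.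

Step 11
Reactants: 27 3-hydroxy-5-methoxy-6,8-bis(3-methylbut-2-en-1-yl)-2-[4-(prop-2-en-1-yloxy)phenyl]-7-[(triisopropylsilyl)oxy]-4H-chromen-4-one
Product: 29 3,7-dihydroxy-2-(4-hydroxyphenyl)-5-methoxy-6,8-bis(3-methylbut-2-en-1-yl)-4H-chromen-4-one, via deallylated flavonol 28 (not isolated)
Conditions: Pd(PPh3)4 (5 mol %), morpholine, THF, rt; then n-Bu4NF, AcOH, 0 °C → rt
Reagents that add atoms: none
Why: Tsuji–Trost deallylation (zerovalent palladium ionises the aryl allyl ether and morpholine traps the π-allyl complex) followed by buffered fluoride cleavage of the aryl silyl ether, two near-neutral operations that leave C-prenyl groups untouched.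

Step 12
Reactants: 29 3,7-dihydroxy-2-(4-hydroxyphenyl)-5-methoxy-6,8-bis(3-methylbut-2-en-1-yl)-4H-chromen-4-one
Product: 30 6,8-diprenylkaempferol
Conditions: MgI2·OEt2 (from Mg and I2 in Et2O), THF, 60 °C
Reagents that add atoms: none
Why: Chelation-controlled demethylation in which magnesium bound between the C4 carbonyl and O5 activates only the peri methyl ether toward SN2 attack by iodide, a non-protic method known to spare prenyl groups and free phenols in 5-methoxyflavonoids.

Compound list
1 | 2-chloro-1,1-dimethoxyethane (chloroacetaldehyde dimethyl acetal) | COC(CCl)OC | starting material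
2 | 1-bromo-3-methylbut-2-ene (prenyl bromide) | CC(C)=CCBr | starting material
3 | lithium methoxyacetylide | [Li]C#COC | intermediate (not isolated)
4 | 1-methoxy-5-methylhex-4-en-1-yne | COC#CCC=C(C)C | intermediate
5 | trichloroacetyl chloride | O=C(Cl)C(Cl)(Cl)Cl | starting material
6 | dichloroketene | O=C=C(Cl)Cl | intermediate (not isolated)
7 | 4,4-dichloro-3-methoxy-2-(3-methylbut-2-en-1-yl)cyclobut-2-en-1-one | O=C1C(CC=C(C)C)=C(OC)C1(Cl)Cl | intermediate
8 | 3-methoxy-2-(3-methylbut-2-en-1-yl)cyclobut-2-en-1-one | O=C1CC(OC)=C1CC=C(C)C | intermediate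
9 | methyl 4-methylpent-3-enoate | COC(=O)CC=C(C)C | starting material
10 | lithium 1,1-dibromo-5-methylhexa-1,4-dien-2-olate | [Li]OC(CC=C(C)C)=C(Br)Br | intermediate (not isolated)
11 | lithium 5-methylhex-4-en-1-yn-1-olate | [Li]OC#CCC=C(C)C | intermediate (not isolated)
12 | triisopropyl[(5-methylhex-4-en-1-yn-1-yl)oxy]silane | CC(C)=CCC#CO[Si](C(C)C)(C(C)C)C(C)C | intermediate
13 | 3-methoxy-2-(3-methylbut-2-en-1-yl)buta-1,3-dien-1-one (vinylketene) | O=C=C(CC=C(C)C)C(OC)=C | intermediate (not isolated)
14 | 4-(1-methoxyethenyl)-2,4-bis(3-methylbut-2-en-1-yl)-3-[(triisopropylsilyl)oxy]cyclobut-2-en-1-one (racemic) | O=C1C(CC=C(C)C)=C(O[Si](C(C)C)(C(C)C)C(C)C)C1(CC=C(C)C)C(OC)=C | intermediate (not isolated)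
15 | (3E)-5-methoxy-2,4-bis(3-methylbut-2-en-1-yl)-3-[(triisopropylsilyl)oxy]hexa-1,3,5-trien-1-one (ketene and methoxyvinyl termini cis) | O=C=C(CC=C(C)C)/C(O[Si](C(C)C)(C(C)C)C(C)C)=C(/CC=C(C)C)C(OC)=C | intermediate (not isolated)
16 | 5-methoxy-2,4-bis(3-methylbut-2-en-1-yl)-3-[(triisopropylsilyl)oxy]cyclohexa-2,4-dien-1-one | O=C1CC(OC)=C(CC=C(C)C)C(O[Si](C(C)C)(C(C)C)C(C)C)=C1CC=C(C)C | intermediate (not isolated)
17 | 5-methoxy-2,4-bis(3-methylbut-2-en-1-yl)-3-[(triisopropylsilyl)oxy]phenol | COc1cc(O)c(CC=C(C)C)c(O[Si](C(C)C)(C(C)C)C(C)C)c1CC=C(C)C | intermediate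
18 | triisopropyl[3-methoxy-5-(methoxymethoxy)-2,6-bis(3-methylbut-2-en-1-yl)phenoxy]silane | COCOc1cc(OC)c(CC=C(C)C)c(O[Si](C(C)C)(C(C)C)C(C)C)c1CC=C(C)C | intermediate
19 | 4-(prop-2-en-1-yloxy)benzaldehyde | C=CCOc1ccc(C=O)cc1 | starting material
20 | diethyl {2-[methoxy(methyl)amino]-2-oxoethyl}phosphonate | CCOP(=O)(CC(=O)N(C)OC)OCC | starting material
21 | (2E)-N-methoxy-N-methyl-3-[4-(prop-2-en-1-yloxy)phenyl]prop-2-enamide | C=CCOc1ccc(/C=C/C(=O)N(C)OC)cc1 | intermediate
22 | {2-methoxy-6-(methoxymethoxy)-3,5-bis(3-methylbut-2-en-1-yl)-4-[(triisopropylsilyl)oxy]phenyl}lithium | [Li]c1c(OC)c(CC=C(C)C)c(O[Si](C(C)C)(C(C)C)C(C)C)c(CC=C(C)C)c1OCOC | intermediate (not isolated)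
23 | (2E)-1-{6-methoxy-2-(methoxymethoxy)-3,5-bis(3-methylbut-2-en-1-yl)-4-[(triisopropylsilyl)oxy]phenyl}-3-[4-(prop-2-en-1-yloxy)phenyl]prop-2-en-1-one | C=CCOc1ccc(/C=C/C(=O)c2c(OC)c(CC=C(C)C)c(O[Si](C(C)C)(C(C)C)C(C)C)c(CC=C(C)C)c2OCOC)cc1 | intermediate
24 | (2E)-1-{2-hydroxy-6-methoxy-3,5-bis(3-methylbut-2-en-1-yl)-4-[(triisopropylsilyl)oxy]phenyl}-3-[4-(prop-2-en-1-yloxy)phenyl]prop-2-en-1-one | C=CCOc1ccc(/C=C/C(=O)c2c(OC)c(CC=C(C)C)c(O[Si](C(C)C)(C(C)C)C(C)C)c(CC=C(C)C)c2O)cc1 | intermediate
25 | {2-hydroxy-6-methoxy-3,5-bis(3-methylbut-2-en-1-yl)-4-[(triisopropylsilyl)oxy]phenyl}{trans-3-[4-(prop-2-en-1-yloxy)phenyl]oxiran-2-yl}methanone (racemic, (2R,3S) drawn) | O=C([C@@H]1O[C@H]1c1ccc(OCC=C)cc1)c1c(OC)c(CC=C(C)C)c(O[Si](C(C)C)(C(C)C)C(C)C)c(CC=C(C)C)c1O | intermediate (not isolated)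
26 | trans-3-hydroxy-5-methoxy-6,8-bis(3-methylbut-2-en-1-yl)-2-[4-(prop-2-en-1-yloxy)phenyl]-7-[(triisopropylsilyl)oxy]-2,3-dihydro-4H-chromen-4-one (racemic, (2R,3R) drawn) | C=CCOc1ccc([C@@H]2[C@H](C(=O)c3c(OC)c(CC=C(C)C)c(O[Si](C(C)C)(C(C)C)C(C)C)c(CC=C(C)C)c3O2)O)cc1 | intermediate (not isolated)
27 | 3-hydroxy-5-methoxy-6,8-bis(3-methylbut-2-en-1-yl)-2-[4-(prop-2-en-1-yloxy)phenyl]-7-[(triisopropylsilyl)oxy]-4H-chromen-4-one | C=CCOc1ccc(-c2oc3c(CC=C(C)C)c(O[Si](C(C)C)(C(C)C)C(C)C)c(CC=C(C)C)c(OC)c3c(=O)c2O)cc1 | intermediate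
28 | 3-hydroxy-2-(4-hydroxyphenyl)-5-methoxy-6,8-bis(3-methylbut-2-en-1-yl)-7-[(triisopropylsilyl)oxy]-4H-chromen-4-one | Oc1ccc(-c2oc3c(CC=C(C)C)c(O[Si](C(C)C)(C(C)C)C(C)C)c(CC=C(C)C)c(OC)c3c(=O)c2O)cc1 | intermediate (not isolated)
29 | 3,7-dihydroxy-2-(4-hydroxyphenyl)-5-methoxy-6,8-bis(3-methylbut-2-en-1-yl)-4H-chromen-4-one | COc1c(CC=C(C)C)c(O)c(CC=C(C)C)c2oc(-c3ccc(O)cc3)c(O)c(=O)c12 | intermediate
30 | 6,8-diprenylkaempferol, 3,5,7-trihydroxy-2-(4-hydroxyphenyl)-6,8-bis(3-methylbut-2-en-1-yl)-4H-chromen-4-one | CC(C)=CCc1c(O)c(CC=C(C)C)c2oc(-c3ccc(O)cc3)c(O)c(=O)c2c1O | target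

Total step count: 12.
Longest linear sequence: 10 steps (steps 1, 2, 3, 5, 6, 8, 9, 10, 11, 12, from chloroacetaldehyde dimethyl acetal).

Steps most likely to fail

Step 5. The vinylogous-ester cyclobutenone may open only at temperatures where the vinylketene oligomerises or acylates the product phenol faster than the siloxyalkyne traps it. The fallback generates the same vinylketene 13 at room temperature by base-induced 1,4-dehydrochlorination instead of electrocyclic opening. It sets out from prenyl bromide 2: C-alkylation of methyl acetoacetate (K2CO3, acetone) should give methyl 2-acetyl-5-methylhex-4-enoate F1; enol ether formation (HC(OMe)3, cat. H2SO4, MeOH) should give methyl (2E)-3-methoxy-2-(3-methylbut-2-en-1-yl)but-2-enoate F2 (the Z isomer would serve equally); saponification (LiOH, aq. MeOH) should give (2E)-3-methoxy-2-(3-methylbut-2-en-1-yl)but-2-enoic acid F3; neutral chlorination with Ghosez's reagent should give (2E)-3-methoxy-2-(3-methylbut-2-en-1-yl)but-2-enoyl chloride F4. Slow addition of F4 to Et3N and 12 in PhMe (rt, then 80 °C) forms 13 by γ-deprotonation, and the same [2+2], ring-opening and electrocyclisation sequence returns to the route at phenol 17.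

Step 10. With the 6'-methoxy group the epoxide may be opened 5-exo at the α-carbon (aurone pathway), and hydroxide may strip the silyl ether before epoxidation, after which the doubly ionised chalcone no longer accepts hydroperoxide. The fallback separates epoxidation from ring closure and sets out from chalcone 23, whose phenol is still masked. Anhydrous Weitz–Scheffer epoxidation (t-BuOOH, DBU, CH2Cl2) should give {6-methoxy-2-(methoxymethoxy)-3,5-bis(3-methylbut-2-en-1-yl)-4-[(triisopropylsilyl)oxy]phenyl}{trans-3-[4-(prop-2-en-1-yloxy)phenyl]oxiran-2-yl}methanone F5. HCl in MeOH (rt → 40 °C) then removes the acetal, and the freed phenol opens the protonated epoxide at the benzylic carbon to dihydroflavonol 26. Dehydrogenation of the α-ketol under mild base (air, K2CO3, DMF) returns to the route at flavonol 27.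

Step 4. Deprotonation of the acidic allylic α-CH2 of the β,γ-unsaturated ester may compete with carbonyl addition of LiCHBr2 and lead to enolisation and deconjugation. The fallback reaches the same ynolate by oxidising a lithium acetylide and sets out from prenyl bromide 2. CuCl-catalysed coupling with HC≡CMgBr (THF) should give 5-methylhex-4-en-1-yne F6; deprotonation with LiN(SiMe3)2 (THF, −78 °C) and oxygen transfer from t-BuOOLi (−78 → 0 °C) should give ynolate 11, and silylation with i-Pr3SiOTf returns to the route at siloxyalkyne 12.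

Further compounds
F1 | step 5 | methyl 2-acetyl-5-methylhex-4-enoate (racemic) | COC(=O)C(CC=C(C)C)C(C)=O
F2 | step 5 | methyl (2E)-3-methoxy-2-(3-methylbut-2-en-1-yl)but-2-enoate | CO/C(C)=C(\CC=C(C)C)C(=O)OC
F3 | step 5 | (2E)-3-methoxy-2-(3-methylbut-2-en-1-yl)but-2-enoic acid | CO/C(C)=C(\CC=C(C)C)C(=O)O
F4 | step 5 | (2E)-3-methoxy-2-(3-methylbut-2-en-1-yl)but-2-enoyl chloride | CO/C(C)=C(\CC=C(C)C)C(=O)Cl
F5 | step 10 | {6-methoxy-2-(methoxymethoxy)-3,5-bis(3-methylbut-2-en-1-yl)-4-[(triisopropylsilyl)oxy]phenyl}{trans-3-[4-(prop-2-en-1-yloxy)phenyl]oxiran-2-yl}methanone (racemic, (2R,3S) drawn) | O=C([C@@H]1O[C@H]1c1ccc(OCC=C)cc1)c1c(OC)c(CC=C(C)C)c(O[Si](C(C)C)(C(C)C)C(C)C)c(CC=C(C)C)c1OCOC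
F6 | step 4 | 5-methylhex-4-en-1-yne | C#CCC=C(C)C
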